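**Retrosynthetic overview**
- The plan rests on ring A of the chlorine-free chromone (C4a, C5, C6, C7, C8, C8a). Its only substituent is the C7 hydroxyl, para to C4a and meta to the O1-bearing C8a, with hydrogens at C5, C6 and C8, which is the imprint of a 1-methoxy-3-silyloxybutadiene.
- After unmasking two methyl ethers, cutting C8–C8a and C4a–C5 gives a 3-aryl-5-bromo-4-pyranone and the silyloxydiene. A [4+2] addition across the brominated C5=C6 bond, then loss of methanol and HBr, closes this benzo ring last.
- The bromopyranone comes from 3,5-dibromo-4H-pyran-4-one and an arylboronate by a single Suzuki coupling. The boronate comes from a diaryl ether bromide made by Chan–Lam O-arylation.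
- The phenol partner is 8-chloro-4'-hydroxy-7-methoxyisoflavone, built from 2-chlororesorcinol and 4-hydroxyphenylacetic acid through a deoxybenzoin.
- Ring order: pyranone ring of the chlorinated chromone (step 1), attachment of the purchased 4-pyranone ring (step 6), benzo ring A of the second chromone (step 7).

Key step: step 7

Remark on the chemistry: the target is achiral; the two intermediates of step 7 that are not isolated are racemic, and their SMILES show one enantiomer with the expected relative configuration.

**Step 1**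
Reactants: 1 2-chlororesorcinol; 2 4-hydroxyphenylacetic acid
Product: 4 8-chloro-7-hydroxy-3-(4-hydroxyphenyl)-4H-chromen-4-one, via deoxybenzoin 3 (not isolated)
Conditions: BF3·OEt2, 85 °C; then DMF, MsCl, 50 to 80 °C; aqueous work-up
Reagents that add atoms: N,N-dimethylformamide, CN(C)C=O
Why: BF3-promoted Friedel–Crafts C-acylation at C4 of the resorcinol (ortho to one hydroxyl, para to the other, C4 and C6 being equivalent) should give deoxybenzoin 3, whose methylene is formylated by the DMF/MsCl Vilsmeier-type reagent and closes onto the ortho hydroxyl, the established one-pot isoflavone synthesis.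

**Step 2**
Reactants: 4 8-chloro-7-hydroxy-3-(4-hydroxyphenyl)-4H-chromen-4-one
Product: 5 8-chloro-3-(4-hydroxyphenyl)-7-methoxy-4H-chromen-4-one
Conditions: MeI (1.2 equiv), KHCO3 (1.2 equiv), DMF, 40 °C
Reagents that add atoms: iodomethane, CI
Why: Williamson O-methylation under bicarbonate control, in which the 7-hydroxyl, a vinylogous acid para to C4=O and further acidified by the ortho chlorine, is the only phenol ionised, so the 4'-hydroxyl should stay free.

**Step 3**
Reactants: 5 8-chloro-3-(4-hydroxyphenyl)-7-methoxy-4H-chromen-4-one; 6 5-bromo-2-methoxyphenylboronic acid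
Product: 7 3-[4-(5-bromo-2-methoxyphenoxy)phenyl]-8-chloro-7-methoxy-4H-chromen-4-one
Conditions: Cu(OAc)2 (1 equiv), pyridine, 4 Å MS, CH2Cl2, O2 (balloon), rt
Reagents that add atoms: none
Why: Chan–Lam–Evans oxidative O-arylation of the 4'-phenol at room temperature should form the diaryl ether while the aryl bromide and chloride, which copper does not activate under these conditions, remain, dioxygen returning the copper to the divalent state so that Cu(OAc)2 is not consumed.

**Step 4**
Reactants: 7 3-[4-(5-bromo-2-methoxyphenoxy)phenyl]-8-chloro-7-methoxy-4H-chromen-4-one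
Product: 8 8-chloro-7-methoxy-3-{4-[2-methoxy-5-(4,4,5,5-tetramethyl-1,3,2-dioxaborolan-2-yl)phenoxy]phenyl}-4H-chromen-4-one
Conditions: B2pin2 (1.2 equiv), Pd(dppf)Cl2 (5 mol%), KOAc, 1,4-dioxane, 85 °C
Reagents that add atoms: bis(pinacolato)diboron, CC1(C)OB(OC1(C)C)B1OC(C)(C)C(C)(C)O1
Why: Miyaura borylation, in which zerovalent palladium inserts into the aryl C–Br bond far faster than into the flanked, electron-rich C8–Cl bond and KOAc is too weak a base to open the chromone ring.

**Step 5**
Reactants: 9 4H-pyran-4-one
Product: 10 3,5-dibromo-4H-pyran-4-one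
Conditions: Br2 (2.2 equiv), NaOAc, AcOH, rt to 50 °C
Reagents that add atoms: bromine, BrBr
Why: Electrophilic bromination of the two nucleophilic α-carbons (C3 and C5) of the vinylogous ester by addition–elimination, buffered by acetate, should give the symmetric dibromide.

**Step 6**
Reactants: 8 8-chloro-7-methoxy-3-{4-[2-methoxy-5-(4,4,5,5-tetramethyl-1,3,2-dioxaborolan-2-yl)phenoxy]phenyl}-4H-chromen-4-one; 10 3,5-dibromo-4H-pyran-4-one
Product: 11 3-bromo-5-{3-[4-(8-chloro-7-methoxy-4-oxo-4H-chromen-3-yl)phenoxy]-4-methoxyphenyl}-4H-pyran-4-one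
Conditions: 10 (3 equiv), Pd(PPh3)4 (5 mol%), K3PO4, 1,4-dioxane/H2O 10:1, 60 °C
Reagents that add atoms: none
Why: Suzuki–Miyaura coupling in which the threefold excess of the more electron-poor dibromide should make the first oxidative addition outrun a second coupling of the arylated product, while the mild phosphate base spares both pyranone rings.

**Step 7**
Reactants: 11 3-bromo-5-{3-[4-(8-chloro-7-methoxy-4-oxo-4H-chromen-3-yl)phenoxy]-4-methoxyphenyl}-4H-pyran-4-one; 12 (E)-1-methoxy-3-(trimethylsilyloxy)buta-1,3-diene
Product: 15 3-{3-[4-(8-chloro-7-methoxy-4-oxo-4H-chromen-3-yl)phenoxy]-4-methoxyphenyl}-7-hydroxy-4H-chromen-4-one, via cis-fused bromo cycloadduct 13 (not isolated), via bromo enone 14 (not isolated)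
Conditions: 12 (5 equiv), toluene, 130 °C, sealed tube; then 1 M HCl, THF, 0 °C; then DBU (3 equiv), CH2Cl2, 0 °C to rt
Reagents that add atoms: none
Why: Proposed new method: a 5-bromo-3-aryl-4-pyranone has not been used as a dienophile, but the α-bromine lowers the LUMO of the C5=C6 enone bond, so electron-rich diene 12 should add in a concerted, asynchronous normal-demand [4+2] cycloaddition, its CH2 terminus bonding to C6 (the β-carbon) and its CH(OMe) terminus to the brominated C5, to give cis-fused adduct 13. The closest known reactions are Diels–Alder additions of 1-methoxy-3-silyloxybutadienes to 2-bromocycloalkenones and to 3-acceptor-substituted chromones, followed by elimination to phenols. Ring A, a six-membered carbocycle, is closed by this intermolecular [4+2] annulation (bonds C8–C8a and C4a–C5), and the three stereocentres of 13 (cis fusion from suprafacial addition, endo methoxy) are transient and vanish on aromatisation, so no stereocontrol is required. Because Br at C4a and H at C8a are cis in 13, an anti E2 loss of HBr is not available at that stage, so dilute acid first cleaves the silyl enol ether and expels methanol (E1cB) to give γ-bromo enone 14, and DBU then enolises the C7 ketone towards C8 so that HBr leaves across C4a–C8a from a cyclohexadienolate in a syn elimination driven by aromatisation, bromine serving as activator and leaving group with no oxidant. The step needs site selectivity and a defined diene orientation: the brominated C5=C6 bond is more electron-poor and less hindered than the aryl-bearing C2=C3 bonds of the pyranone and of the chlorinated isoflavone, whose adducts could not aromatise, and the enone polarity places the silyloxy carbon para to C4a, that is at C7.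

**Step 8**
Reactants: 15 3-{3-[4-(8-chloro-7-methoxy-4-oxo-4H-chromen-3-yl)phenoxy]-4-methoxyphenyl}-7-hydroxy-4H-chromen-4-one
Product: 16 Bisoflavolin K
Conditions: BBr3 (8 equiv), CH2Cl2, −78 °C to rt; then H2O
Reagents that add atoms: none
Why: BBr3 ether cleavage (Lewis acid complexation, then SN2 attack of bromide on methyl) should remove both aryl methyl ethers while the diaryl ether, the aryl chloride and the chromone rings are inert, the excess covering complexation by the carbonyls and the free phenol.

**Compound list**
1 | 2-chlororesorcinol (2-chlorobenzene-1,3-diol) | Oc1cccc(O)c1Cl | starting material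
2 | 4-hydroxyphenylacetic acid | O=C(O)Cc1ccc(O)cc1 | starting material
3 | 1-(3-chloro-2,4-dihydroxyphenyl)-2-(4-hydroxyphenyl)ethan-1-one (deoxybenzoin) | O=C(Cc1ccc(O)cc1)c1ccc(O)c(Cl)c1O | intermediate
4 | 8-chloro-7-hydroxy-3-(4-hydroxyphenyl)-4H-chromen-4-one | O=c1c(-c2ccc(O)cc2)coc2c(Cl)c(O)ccc12 | intermediate
5 | 8-chloro-3-(4-hydroxyphenyl)-7-methoxy-4H-chromen-4-one | O=c1c(-c2ccc(O)cc2)coc2c(Cl)c(OC)ccc12 | intermediate
6 | 5-bromo-2-methoxyphenylboronic acid | COc1ccc(Br)cc1B(O)O | starting material
7 | 3-[4-(5-bromo-2-methoxyphenoxy)phenyl]-8-chloro-7-methoxy-4H-chromen-4-one | COc1ccc(Br)cc1Oc1ccc(-c2coc3c(Cl)c(OC)ccc3c2=O)cc1 | intermediate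
8 | 8-chloro-7-methoxy-3-{4-[2-methoxy-5-(4,4,5,5-tetramethyl-1,3,2-dioxaborolan-2-yl)phenoxy]phenyl}-4H-chromen-4-one | COc1ccc(B2OC(C)(C)C(C)(C)O2)cc1Oc1ccc(-c2coc3c(Cl)c(OC)ccc3c2=O)cc1 | intermediate
9 | 4H-pyran-4-one | O=c1ccocc1 | starting material
10 | 3,5-dibromo-4H-pyran-4-one | O=c1c(Br)cocc1Br | intermediate
11 | 3-bromo-5-{3-[4-(8-chloro-7-methoxy-4-oxo-4H-chromen-3-yl)phenoxy]-4-methoxyphenyl}-4H-pyran-4-one | O=c1c(Br)cocc1-c1ccc(OC)c(Oc2ccc(-c3coc4c(Cl)c(OC)ccc4c3=O)cc2)c1 | intermediate
12 | (E)-1-methoxy-3-(trimethylsilyloxy)buta-1,3-diene | CO/C=C/C(=C)O[Si](C)(C)C | starting material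
13 | racemic cis-fused 4a-bromo-5-methoxy-7-(trimethylsilyloxy)-4a,5,8,8a-tetrahydro-4H-chromen-4-one carrying the aryl group of 11 at C3; Br at C4a and H at C8a cis, OMe at C5 trans to Br | O=C1C(c3ccc(OC)c(Oc4ccc(-c5coc6c(Cl)c(OC)ccc6c5=O)cc4)c3)=CO[C@@H]2CC(O[Si](C)(C)C)=C[C@H](OC)[C@]12Br | intermediate
14 | racemic cis-4a-bromo-4a,8a-dihydro-4H-chromene-4,7(8H)-dione carrying the aryl group of 11 at C3; Br at C4a and H at C8a cis | O=C1C(c3ccc(OC)c(Oc4ccc(-c5coc6c(Cl)c(OC)ccc6c5=O)cc4)c3)=CO[C@@H]2CC(=O)C=C[C@]12Br | intermediate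
15 | 3-{3-[4-(8-chloro-7-methoxy-4-oxo-4H-chromen-3-yl)phenoxy]-4-methoxyphenyl}-7-hydroxy-4H-chromen-4-one | O=c1c(-c2ccc(OC)c(Oc3ccc(-c4coc5c(Cl)c(OC)ccc5c4=O)cc3)c2)coc2cc(O)ccc12 | intermediate
16 | Bisoflavolin K, 3-{3-[4-(8-chloro-7-hydroxy-4-oxo-4H-chromen-3-yl)phenoxy]-4-hydroxyphenyl}-7-hydroxy-4H-chromen-4-one | O=c1c(-c2ccc(O)c(Oc3ccc(-c4coc5c(Cl)c(O)ccc5c4=O)cc3)c2)coc2cc(O)ccc12 | target

**Step count**
Total: 8 steps. Longest linear sequence: 7 steps (steps 1, 2, 3, 4, 6, 7, 8); step 5 is a one-step side branch.

**Steps most likely to fail**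

Step 7 (Diels–Alder benzannulation). The bromopyranone may be too weak a dienophile, so that the diene oligomerises before cycloaddition. After the acid treatment, base may also open the dihydropyranone ring by β-elimination of the ring oxygen instead of removing HBr. The fallback attaches the second chromone as a preformed ring by known chemistry; it sets out from boronate 8 and rejoins the route at target 16. Purchased 2'-hydroxy-4'-methoxyacetophenone is condensed with DMF-DMA (95 °C) to (E)-3-(dimethylamino)-1-(2-hydroxy-4-methoxyphenyl)prop-2-en-1-one F1. Iodine in CHCl3 at rt cyclises F1 to 3-iodo-7-methoxy-4H-chromen-4-one F2. Suzuki–Miyaura coupling of F2 with 8 (Pd(dppf)Cl2, K3PO4, dioxane/H2O, 70 °C) should give 3-{3-[4-(8-chloro-7-methoxy-4-oxo-4H-chromen-3-yl)phenoxy]-4-methoxyphenyl}-7-methoxy-4H-chromen-4-one F3. BBr3 in CH2Cl2 then cleaves all three methyl ethers to 16.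

Step 6 (mono-Suzuki coupling). Arylation may proceed at both C–Br bonds, the electron-poor dibromide may be opened by the aqueous base, and the boronate may protodeboronate. The fallback replaces statistical control by halogen differentiation; it sets out from boronate 8 and returns at 11. Purchased 3-bromo-4H-pyran-4-one (O=c1ccocc1Br) is iodinated at C5 with I2 and (NH4)2Ce(NO3)6 in MeCN at 70 °C to 3-bromo-5-iodo-4H-pyran-4-one F4. Coupling of F4 with 8 (Pd(PPh3)4, K3PO4, dioxane/H2O, 40 °C) should occur at the C–I bond only and give 11.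

Step 3 (Chan–Lam O-arylation). Transmetalation of the ortho-methoxy boronic acid may be slow, so that protodeboronation and oxidative homocoupling consume it before the C–O bond forms. The fallback is an Ullmann-type coupling with an aryl iodide; it sets out from phenol 5 and returns at 7. Phenol 5 and purchased 4-bromo-2-iodoanisole (COc1ccc(Br)cc1I) are coupled with CuI, N,N-dimethylglycine and Cs2CO3 in dioxane at 90 °C, the C–I bond reacting ahead of C–Br. This gives 7 directly, so no new compound arises on this way (F0).

**Further compounds**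
F1 | step 7 | (E)-3-(dimethylamino)-1-(2-hydroxy-4-methoxyphenyl)prop-2-en-1-one | CN(C)/C=C/C(=O)c1ccc(OC)cc1O
F2 | step 7 | 3-iodo-7-methoxy-4H-chromen-4-one | COc1ccc2c(c1)occ(I)c2=O
F3 | step 7 | 3-{3-[4-(8-chloro-7-methoxy-4-oxo-4H-chromen-3-yl)phenoxy]-4-methoxyphenyl}-7-methoxy-4H-chromen-4-one | O=c1c(-c2ccc(OC)c(Oc3ccc(-c4coc5c(Cl)c(OC)ccc5c4=O)cc3)c2)coc2cc(OC)ccc12
F4 | step 6 | 3-bromo-5-iodo-4H-pyran-4-one | O=c1c(Br)cocc1I
F0 | step 3 | none | none
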